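The cyclohexenone ring (C1 carbonyl, C2–H, C3–OMe, C4 ketal carbon, C5, C6 allyl-bearing stereocentre) is disconnected at C1–C2. Its C1(=O)–C2=C3(OMe) unit is one specific enol ether of a 1,3-dione and C6 is epimerised by base, so C2 is introduced as the neutral CH2 of a 1-methoxyvinyl group on C4 and C1 as an aldehyde. One Lewis-acid Prins-type cyclisation closes the six-membered ring and returns the enol ether with the methoxy group already on C3. The precursor is an acyclic tert-butyl ester bearing the aryloxy and 1-methoxyvinyl groups on one carbon and an (S)-α-allyl aldehyde; the ester later departs by oxidative decarboxylation in methanol.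

Key step: step 14

Remark: the aryloxy-bearing carbon (C4 of the target) is carried as both configurations from step 10 to step 16; it becomes a planar cation in step 17 and is fixed there.

Step 1
Reactants: 1 pent-4-enoic acid; 2 (4S)-4-benzyl-1,3-oxazolidin-2-one
Product: 4 (4S)-4-benzyl-3-(pent-4-enoyl)-1,3-oxazolidin-2-one, via pent-4-enoic pivalic anhydride 3 (not isolated)
Conditions: t-BuCOCl, Et3N, THF, −20 °C; then 2, LiCl, −20 °C → rt
Reagents that add atoms: none
Why: N-acylation of the oxazolidinone by the mixed pivalic anhydride (LiCl/Et3N variant) transfers the unhindered pentenoyl group and needs no strong base.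

Step 2
Reactants: 4 (4S)-4-benzyl-3-(pent-4-enoyl)-1,3-oxazolidin-2-one
Product: 6 (4S)-4-benzyl-3-[(2R)-2-(hydroxymethyl)pent-4-enoyl]-1,3-oxazolidin-2-one, via trichlorotitanium Z-enolate 5 (not isolated)
Conditions: TiCl4, i-Pr2NEt, CH2Cl2, 0 °C; then 1,3,5-trioxane, TiCl4, 0 °C; aq. NH4Cl
Reagents that add atoms: 1,3,5-trioxane, C1OCOCO1
Why: Auxiliary-controlled aldol-type hydroxymethylation (Evans Cl3Ti enolate with formaldehyde released from trioxane) in which the chelated Z-enolate is attacked on the face away from the benzyl group, setting the (2R) centre that ends as C6 of the target.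

Step 3
Reactants: 6 (4S)-4-benzyl-3-[(2R)-2-(hydroxymethyl)pent-4-enoyl]-1,3-oxazolidin-2-one
Product: 7 (4S)-4-benzyl-3-[(2R)-2-({[tert-butyl(dimethyl)silyl]oxy}methyl)pent-4-enoyl]-1,3-oxazolidin-2-one
Conditions: TBSCl, imidazole, CH2Cl2, rt
Reagents that add atoms: tert-butyl(chloro)dimethylsilane, CC(C)(C)[Si](C)(C)Cl
Why: Standard silylation of a primary alcohol, which keeps the two CH2O arms distinct once the imide is reduced and so preserves the stereocentre.

Step 4
Reactants: 7 (4S)-4-benzyl-3-[(2R)-2-({[tert-butyl(dimethyl)silyl]oxy}methyl)pent-4-enoyl]-1,3-oxazolidin-2-one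
Product: 8 (2S)-2-({[tert-butyl(dimethyl)silyl]oxy}methyl)pent-4-en-1-ol
Conditions: LiBH4, MeOH (1 equiv), THF, 0 °C
Reagents that add atoms: none
Why: Reductive cleavage of the N-acyl oxazolidinone with LiBH4 frees the primary alcohol and the auxiliary without touching the stereocentre (the descriptor changes to S only through the priority rules), and at 0 °C silyl migration between the two oxygens is not expected.

Step 5
Reactants: 8 (2S)-2-({[tert-butyl(dimethyl)silyl]oxy}methyl)pent-4-en-1-ol
Product: 9 tert-butyl{[(2R)-2-(iodomethyl)pent-4-en-1-yl]oxy}dimethylsilane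
Conditions: I2, PPh3, imidazole, CH2Cl2, 0 °C → rt
Reagents that add atoms: iodine, II
Why: Appel-type iodination replaces the primary hydroxyl by SN2 at CH2, leaving the neighbouring stereocentre and the silyl ether untouched.

Step 6
Reactants: 10 3,4-dimethoxyphenol; 11 allyl bromide
Product: 12 4-(allyloxy)-1,2-dimethoxybenzene
Conditions: K2CO3, acetone, reflux
Reagents that add atoms: none
Why: Williamson etherification of a phenoxide with an allylic bromide.

Step 7
Reactants: 12 4-(allyloxy)-1,2-dimethoxybenzene
Product: 13 2-allyl-4,5-dimethoxyphenol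
Conditions: PhNEt2, 200 °C
Reagents that add atoms: none
Why: Aromatic Claisen rearrangement, in which the [3,3] shift goes to the free ortho carbon not flanked by a methoxy group and tautomerisation restores the phenol.

Step 8
Reactants: 14 tert-butyl methyl malonate
Product: 15 tert-butyl methyl 2-diazomalonate
Conditions: 4-AcNHC6H4SO2N3, Et3N, MeCN, 0 °C → rt
Reagents that add atoms: 4-acetamidobenzenesulfonyl azide, CC(=O)Nc1ccc(cc1)S(=O)(=O)N=[N+]=[N-]
Why: Regitz diazo transfer to an active methylene compound under mild amine base, compatible with both esters.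

Step 9
Reactants: 15 tert-butyl methyl 2-diazomalonate; 13 2-allyl-4,5-dimethoxyphenol
Product: 16 1-tert-butyl 3-methyl 2-(2-allyl-4,5-dimethoxyphenoxy)malonate (racemic)
Conditions: Rh2(OAc)4 (1 mol %), benzene, 80 °C, slow addition of 15
Reagents that add atoms: none
Why: O–H insertion of the carbenoid formed from 15 and Rh2(OAc)4 into the phenol, which should outrun cyclopropanation of the allyl group and attack on the arene while the phenol is kept in excess.

Step 10
Reactants: 16 1-tert-butyl 3-methyl 2-(2-allyl-4,5-dimethoxyphenoxy)malonate; 9 tert-butyl{[(2R)-2-(iodomethyl)pent-4-en-1-yl]oxy}dimethylsilane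
Product: 17 1-tert-butyl 3-methyl 2-(2-allyl-4,5-dimethoxyphenoxy)-2-[(2S)-2-({[tert-butyl(dimethyl)silyl]oxy}methyl)pent-4-en-1-yl]malonate (both configurations at C2)
Conditions: Cs2CO3, DMF, 50 °C
Reagents that add atoms: none
Why: Malonic ester alkylation (SN2 of the caesium enolate on the primary iodide) creates the quaternary carbon as both epimers, which is accepted because this centre is erased in step 17, while the existing centre is not involved.

Step 11
Reactants: 17 1-tert-butyl 3-methyl 2-(2-allyl-4,5-dimethoxyphenoxy)-2-[(2S)-2-({[tert-butyl(dimethyl)silyl]oxy}methyl)pent-4-en-1-yl]malonate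
Product: 18 tert-butyl (4S)-2-(2-allyl-4,5-dimethoxyphenoxy)-4-({[tert-butyl(dimethyl)silyl]oxy}methyl)-2-(1-methoxyvinyl)hept-6-enoate (both configurations at C2)
Conditions: Cp2TiMe2, toluene, 70 °C, dark; Et3N-treated silica
Reagents that add atoms: Cp2TiMe2 (dimethyltitanocene), C[Ti](C)(C1C=CC=C1)C1C=CC=C1
Why: Petasis methylenation of an ester by Cp2Ti=CH2, which should select the methyl ester because the tert-butyl ester carbonyl is far more shielded, and which puts the methoxy group on the future C3 with no regiochemical choice.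

Step 12
Reactants: 18 tert-butyl (4S)-2-(2-allyl-4,5-dimethoxyphenoxy)-4-({[tert-butyl(dimethyl)silyl]oxy}methyl)-2-(1-methoxyvinyl)hept-6-enoate
Product: 19 tert-butyl (4S)-2-(2-allyl-4,5-dimethoxyphenoxy)-4-(hydroxymethyl)-2-(1-methoxyvinyl)hept-6-enoate (both configurations at C2)
Conditions: Bu4NF, THF, 0 °C
Reagents that add atoms: none
Why: Fluoride desilylation is non-acidic and so spares the enol ether, and the hindered tert-butyl ester should not lactonise at 0 °C.

Step 13
Reactants: 19 tert-butyl (4S)-2-(2-allyl-4,5-dimethoxyphenoxy)-4-(hydroxymethyl)-2-(1-methoxyvinyl)hept-6-enoate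
Product: 20 tert-butyl (4S)-2-(2-allyl-4,5-dimethoxyphenoxy)-4-formyl-2-(1-methoxyvinyl)hept-6-enoate (both configurations at C2)
Conditions: Dess–Martin periodinane, pyridine, CH2Cl2, 0 °C → rt; used crude
Reagents that add atoms: none
Why: Dess–Martin oxidation buffered with pyridine gives the aldehyde without acid that would hydrolyse the enol ether and without base that would epimerise the α-centre.

Step 14
Reactants: 20 tert-butyl (4S)-2-(2-allyl-4,5-dimethoxyphenoxy)-4-formyl-2-(1-methoxyvinyl)hept-6-enoate
Product: 21 tert-butyl (5S)-5-allyl-1-(2-allyl-4,5-dimethoxyphenoxy)-4-hydroxy-2-methoxycyclohex-2-ene-1-carboxylate (C1 and C4 as mixtures)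
Conditions: Me2AlCl (2 equiv), 2,6-di-tert-butylpyridine, CH2Cl2, −78 → −40 °C; Et3N–MeOH, then aq. NaHCO3; used crude
Reagents that add atoms: none
Why: Me2AlCl binds the aldehyde oxygen, the electron-rich terminal CH2 of the 1-methoxyvinyl group adds to the activated carbonyl carbon (C1–C2 bond) to give a methoxy-stabilised cation at C3, and this cation loses a C2 proton to the hindered pyridine or to an Al–CH3 group, which returns the enol ether inside the new ring. The closest known reaction type is the Lewis-acid carbonyl-ene or Prins-type addition of 2-methoxypropene and other 2-alkoxyalkenes to aldehydes, applied here within one molecule. The six-membered ring closes in a 6-(enolendo)-exo-trig mode, with the attacking C=C inside the ring and the C=O outside it. The only new stereocentre, the carbinol carbon, is left uncontrolled because step 15 oxidises it away, and the allyl-bearing centre is untouched since nothing present at −78 °C can enolise the aldehyde. The step needs carbon attack at the CH2 end and proton loss towards C2 only: the methoxy group directs the attack, and because C4 is quaternary the cation has no other ring proton to lose, so the double bond can only return as C2=C3. Me2AlCl also consumes the released proton as methane, which protects the enol ether, the tert-butyl ester and the new allylic alcohol from protic acid.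

Step 15
Reactants: 21 tert-butyl (5S)-5-allyl-1-(2-allyl-4,5-dimethoxyphenoxy)-4-hydroxy-2-methoxycyclohex-2-ene-1-carboxylate
Product: 22 tert-butyl (5S)-5-allyl-1-(2-allyl-4,5-dimethoxyphenoxy)-2-methoxy-4-oxocyclohex-2-ene-1-carboxylate (both configurations at C1)
Conditions: MnO2, CH2Cl2, rt
Reagents that add atoms: none
Why: Neutral MnO2 oxidation of the allylic alcohol gives the vinylogous ester, removes the uncontrolled carbinol centre and should not epimerise the adjacent allyl-bearing carbon.

Step 16
Reactants: 22 tert-butyl (5S)-5-allyl-1-(2-allyl-4,5-dimethoxyphenoxy)-2-methoxy-4-oxocyclohex-2-ene-1-carboxylate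
Product: 23 (5S)-5-allyl-1-(2-allyl-4,5-dimethoxyphenoxy)-2-methoxy-4-oxocyclohex-2-ene-1-carboxylic acid (both configurations at C1)
Conditions: CF3CO2H–CH2Cl2 (1:4), 0 °C; used at once
Reagents that add atoms: none
Why: Acidolysis of the tert-butyl ester with loss of isobutene needs no base or water, so the vinylogous ester and the C5 centre survive, and both free arene positions are flanked by two substituents, which should suppress tert-butylation.

Step 17
Reactants: 23 (5S)-5-allyl-1-(2-allyl-4,5-dimethoxyphenoxy)-2-methoxy-4-oxocyclohex-2-ene-1-carboxylic acid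
Product: 24 (4R,6S)-6-allyl-4-(2-allyl-4,5-dimethoxyphenoxy)-3,4-dimethoxycyclohex-2-en-1-one
Conditions: Pb(OAc)4, pyridine, MeOH–CH2Cl2, −20 → 0 °C
Reagents that add atoms: methanol, CO
Why: Kochi-type oxidative decarboxylation of the α-aryloxy acid with Pb(OAc)4 gives the aryloxy-stabilised cation at C4, which methanol should capture axially on the half-chair that holds the C6 allyl group pseudo-equatorial, that is on the face trans to allyl, so that C4 becomes (R), while pyridine buffers the acetic acid and prevents ketal exchange.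

Compound list
1 | pent-4-enoic acid | C=CCCC(=O)O | starting material
2 | (4S)-4-benzyl-1,3-oxazolidin-2-one | O=C1N[C@@H](Cc2ccccc2)CO1 | starting material
3 | pent-4-enoic pivalic anhydride | C=CCCC(=O)OC(=O)C(C)(C)C | intermediate
4 | (4S)-4-benzyl-3-(pent-4-enoyl)-1,3-oxazolidin-2-one | C=CCCC(=O)N1[C@@H](Cc2ccccc2)COC1=O | intermediate
5 | trichlorotitanium Z-enolate of 4 | C=CC/C=C(\O[Ti](Cl)(Cl)Cl)N1[C@@H](Cc2ccccc2)COC1=O | intermediate
6 | (4S)-4-benzyl-3-[(2R)-2-(hydroxymethyl)pent-4-enoyl]-1,3-oxazolidin-2-one | C=CC[C@H](CO)C(=O)N1[C@@H](Cc2ccccc2)COC1=O | intermediate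
7 | (4S)-4-benzyl-3-[(2R)-2-({[tert-butyl(dimethyl)silyl]oxy}methyl)pent-4-enoyl]-1,3-oxazolidin-2-one | C=CC[C@H](CO[Si](C)(C)C(C)(C)C)C(=O)N1[C@@H](Cc2ccccc2)COC1=O | intermediate
8 | (2S)-2-({[tert-butyl(dimethyl)silyl]oxy}methyl)pent-4-en-1-ol | C=CC[C@H](CO[Si](C)(C)C(C)(C)C)CO | intermediate
9 | tert-butyl{[(2R)-2-(iodomethyl)pent-4-en-1-yl]oxy}dimethylsilane | C=CC[C@H](CO[Si](C)(C)C(C)(C)C)CI | intermediate
10 | 3,4-dimethoxyphenol | COc1ccc(O)cc1OC | starting material
11 | allyl bromide | C=CCBr | starting material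
12 | 4-(allyloxy)-1,2-dimethoxybenzene | C=CCOc1ccc(OC)c(OC)c1 | intermediate
13 | 2-allyl-4,5-dimethoxyphenol | C=CCc1cc(OC)c(OC)cc1O | intermediate
14 | tert-butyl methyl malonate | COC(=O)CC(=O)OC(C)(C)C | starting material
15 | tert-butyl methyl 2-diazomalonate | COC(=O)C(=[N+]=[N-])C(=O)OC(C)(C)C | intermediate
16 | 1-tert-butyl 3-methyl 2-(2-allyl-4,5-dimethoxyphenoxy)malonate (racemic) | C=CCc1cc(OC)c(OC)cc1OC(C(=O)OC)C(=O)OC(C)(C)C | intermediate
17 | 1-tert-butyl 3-methyl 2-(2-allyl-4,5-dimethoxyphenoxy)-2-[(2S)-2-({[tert-butyl(dimethyl)silyl]oxy}methyl)pent-4-en-1-yl]malonate (both configurations at C2) | C=CCc1cc(OC)c(OC)cc1OC(C(=O)OC)(C(=O)OC(C)(C)C)C[C@H](CC=C)CO[Si](C)(C)C(C)(C)C | intermediate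
18 | tert-butyl (4S)-2-(2-allyl-4,5-dimethoxyphenoxy)-4-({[tert-butyl(dimethyl)silyl]oxy}methyl)-2-(1-methoxyvinyl)hept-6-enoate (both configurations at C2) | C=CCc1cc(OC)c(OC)cc1OC(C(=O)OC(C)(C)C)(C(=C)OC)C[C@H](CC=C)CO[Si](C)(C)C(C)(C)C | intermediate
19 | tert-butyl (4S)-2-(2-allyl-4,5-dimethoxyphenoxy)-4-(hydroxymethyl)-2-(1-methoxyvinyl)hept-6-enoate (both configurations at C2) | C=CCc1cc(OC)c(OC)cc1OC(C(=O)OC(C)(C)C)(C(=C)OC)C[C@H](CC=C)CO | intermediate
20 | tert-butyl (4S)-2-(2-allyl-4,5-dimethoxyphenoxy)-4-formyl-2-(1-methoxyvinyl)hept-6-enoate (both configurations at C2) | C=CCc1cc(OC)c(OC)cc1OC(C(=O)OC(C)(C)C)(C(=C)OC)C[C@H](CC=C)C=O | intermediate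
21 | tert-butyl (5S)-5-allyl-1-(2-allyl-4,5-dimethoxyphenoxy)-4-hydroxy-2-methoxycyclohex-2-ene-1-carboxylate (C1 and C4 as mixtures) | C=CCc1cc(OC)c(OC)cc1OC1(C(=O)OC(C)(C)C)C[C@H](CC=C)C(O)C=C1OC | intermediate
22 | tert-butyl (5S)-5-allyl-1-(2-allyl-4,5-dimethoxyphenoxy)-2-methoxy-4-oxocyclohex-2-ene-1-carboxylate (both configurations at C1) | C=CCc1cc(OC)c(OC)cc1OC1(C(=O)OC(C)(C)C)C[C@H](CC=C)C(=O)C=C1OC | intermediate
23 | (5S)-5-allyl-1-(2-allyl-4,5-dimethoxyphenoxy)-2-methoxy-4-oxocyclohex-2-ene-1-carboxylic acid (both configurations at C1) | C=CCc1cc(OC)c(OC)cc1OC1(C(=O)O)C[C@H](CC=C)C(=O)C=C1OC | intermediate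
24 | (4R,6S)-6-allyl-4-(2-allyl-4,5-dimethoxyphenoxy)-3,4-dimethoxycyclohex-2-en-1-one | C=CCc1cc(OC)c(OC)cc1O[C@]1(OC)C[C@H](CC=C)C(=O)C=C1OC | target

Total step count: 17. Longest linear sequence: 13 steps (steps 1–5 and 10–17).

Steps most likely to fail

Step 14. The enol ether is inductively deactivated by the aryloxy and ester groups on the neighbouring carbon and may add to the aluminium-bound aldehyde too slowly, so that methyl transfer from aluminium competes. The product alkoxide may also ionise at C1 under the Lewis acid, and the enol ether may be lost on work-up. The fallback replaces the aldol-type addition by an acylation and sets out from aldehyde 20. Chlorite oxidation (NaClO2, NaH2PO4, 2-methylbut-2-ene in large excess, t-BuOH–H2O, 0 °C) gives (2S)-2-allyl-4-(2-allyl-4,5-dimethoxyphenoxy)-4-(tert-butoxycarbonyl)-5-methoxyhex-5-enoic acid F1, which is used at once so that the acid does not add to its own enol ether. 1-Chloro-N,N,2-trimethylprop-1-en-1-amine in CH2Cl2 at 0 °C converts it under neutral conditions into tert-butyl (4S)-2-(2-allyl-4,5-dimethoxyphenoxy)-4-(chlorocarbonyl)-2-(1-methoxyvinyl)hept-6-enoate F2. ZnCl2 (catalytic) with 2,6-di-tert-butylpyridine then lets the enol ether CH2 attack the acyl chloride; this C-acylation of an enol ether forms the same C1–C2 bond at the ketone oxidation level, with loss of HCl. The route is rejoined at enone 22, and step 15 is no longer needed.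

Step 17. Methanol may capture the cation on both faces, the acetic acid released may exchange the aryloxy group for methoxy, and tetravalent lead may attack the electron-rich arene or the alkenes. The fallback separates decarboxylation from ketal formation and uses no strong oxidant; it sets out from acid 23. Coupling with 1-hydroxypyridine-2(1H)-thione (N,N'-dicyclohexylcarbodiimide, CH2Cl2, 0 °C, dark) gives the thiohydroxamate ester 2-thioxopyridin-1(2H)-yl (5S)-5-allyl-1-(2-allyl-4,5-dimethoxyphenoxy)-2-methoxy-4-oxocyclohex-2-ene-1-carboxylate F3. Visible-light irradiation at rt triggers the Barton decarboxylative rearrangement to (6S)-6-allyl-4-(2-allyl-4,5-dimethoxyphenoxy)-3-methoxy-4-(pyridin-2-ylsulfanyl)cyclohex-2-en-1-one F4. AgOSO2CF3 with methanol and 2,6-di-tert-butylpyridine in CH2Cl2 at −40 °C then removes the thiolate and lets methanol add to the same aryloxy cation, again trans to allyl. The route is rejoined at target 24.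

Step 11. Methylenation of the methyl ester beside a fully substituted carbon may stall, forcing conditions may also methylenate the tert-butyl ester, and the enol ether may hydrolyse during purification. The fallback makes the enol ether by O-methylation of a ketone enolate and sets out from phenol 13 and iodide 9. Alkylation of 13 with tert-butyl 2-chloro-3-oxobutanoate (K2CO3, acetone) gives tert-butyl 2-(2-allyl-4,5-dimethoxyphenoxy)-3-oxobutanoate F5. C-Alkylation with 9 (Cs2CO3, DMF, 50 °C) gives tert-butyl (4S)-2-acetyl-2-(2-allyl-4,5-dimethoxyphenoxy)-4-({[tert-butyl(dimethyl)silyl]oxy}methyl)hept-6-enoate F6. Its potassium enolate (KN(SiMe3)2, THF–DMPU, −78 °C) can form only towards the methyl group and is O-methylated with MeOSO2CF3. The route is rejoined at enol ether 18.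

Further compounds
F1 | step 14 | (2S)-2-allyl-4-(2-allyl-4,5-dimethoxyphenoxy)-4-(tert-butoxycarbonyl)-5-methoxyhex-5-enoic acid (both configurations at C4) | C=CCc1cc(OC)c(OC)cc1OC(C(=O)OC(C)(C)C)(C(=C)OC)C[C@H](CC=C)C(=O)O
F2 | step 14 | tert-butyl (4S)-2-(2-allyl-4,5-dimethoxyphenoxy)-4-(chlorocarbonyl)-2-(1-methoxyvinyl)hept-6-enoate (both configurations at C2) | C=CCc1cc(OC)c(OC)cc1OC(C(=O)OC(C)(C)C)(C(=C)OC)C[C@H](CC=C)C(Cl)=O
F3 | step 17 | 2-thioxopyridin-1(2H)-yl (5S)-5-allyl-1-(2-allyl-4,5-dimethoxyphenoxy)-2-methoxy-4-oxocyclohex-2-ene-1-carboxylate (both configurations at C1) | C=CCc1cc(OC)c(OC)cc1OC1(C(=O)ON2C=CC=CC2=S)C[C@H](CC=C)C(=O)C=C1OC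
F4 | step 17 | (6S)-6-allyl-4-(2-allyl-4,5-dimethoxyphenoxy)-3-methoxy-4-(pyridin-2-ylsulfanyl)cyclohex-2-en-1-one (both configurations at C4) | C=CCc1cc(OC)c(OC)cc1OC1(Sc2ccccn2)C[C@H](CC=C)C(=O)C=C1OC
F5 | step 11 | tert-butyl 2-(2-allyl-4,5-dimethoxyphenoxy)-3-oxobutanoate (racemic) | C=CCc1cc(OC)c(OC)cc1OC(C(C)=O)C(=O)OC(C)(C)C
F6 | step 11 | tert-butyl (4S)-2-acetyl-2-(2-allyl-4,5-dimethoxyphenoxy)-4-({[tert-butyl(dimethyl)silyl]oxy}methyl)hept-6-enoate (both configurations at C2) | C=CCc1cc(OC)c(OC)cc1OC(C(C)=O)(C(=O)OC(C)(C)C)C[C@H](CC=C)CO[Si](C)(C)C(C)(C)C
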